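**Retrosynthetic overview**
1. The plan rests on the trans-fused α-methylene-γ-butyrolactone (O–C6, C7–C11, C11=C13, C12=O) lying next to the C8 acyloxy carbon. C11 and the C8 oxygen are syn across the C7–C8 bond of the ten-membered carbocycle (C1–C10), which the 3(2H)-furanone oxygen bridges between C3 and C10.
2. That pattern is the adduct of a C6 propiolate across a Z-C7=C8 ring alkene: a palladium-catalysed borylative enyne cyclisation forms C7–C11 and C8–B; oxidation, isobutyrylation and desilylation follow.
3. The Z-C7=C8 alkene comes from ring-closing metathesis of a furanone carrying an allyl group at C10 and a vinyl carbinol at C6; the furanone comes from gold-catalysed 5-endo-dig closure of a hydroxy ynone.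
4. The hydroxy ynone is joined from a Weinreb amide (C1, C8–C10, C14; from (S)-lactic acid by dioxolanone allylation) and a terminal enyne (C2–C7, C15; C6 set by Sharpless kinetic resolution, the 4Z alkene by trans-hydroalumination–iodination and Negishi ethynylation).
5. Ring order: furanone, then the nine-membered oxa-bridged ring (the ten-membered carbocycle), then the lactone.

Key step: step 14

Remark: the bicyclic compounds carry germacrane numbering (C1 ketone, C2=C3, ring oxygen between C3 and C10, C4=C5 with C15 on C4, C6 to C9, C10 with methyl C14, lactone carbons C11 to C13); the lactate unit is taken as free (S)-lactic acid, from which the dioxolanone forms directly.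

Step 1
Reactants: 1 (S)-lactic acid
Product: 2 (2S,5S)-2-tert-butyl-5-methyl-1,3-dioxolan-4-one (cis)
Conditions: pivalaldehyde, TsOH·H2O (cat.), H2SO4 (cat.), pentane, reflux (Dean–Stark); crystallisation from Et2O/pentane, −78 °C
Reagents that add atoms: pivalaldehyde, CC(C)(C)C=O
Why: Acid-catalysed acetalisation with azeotropic removal of water favours the cis dioxolanone, which is purified by cold crystallisation, so the lactate stereocentre is stored in the new acetal carbon.

Step 2
Reactants: 2 (2S,5S)-2-tert-butyl-5-methyl-1,3-dioxolan-4-one; 3 allyl bromide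
Product: 5 (2S,5R)-5-allyl-2-tert-butyl-5-methyl-1,3-dioxolan-4-one, via lithium enolate 4 (not isolated)
Conditions: LiN(iPr)2, THF, −78 °C; then allyl bromide, −78 → −30 °C
Reagents that add atoms: none
Why: Self-regeneration of stereocentres: the planar enolate is alkylated anti to the tert-butyl group, so allyl takes the place of the former hydrogen and the quaternary centre (C10 of the target) is fixed as R.

Step 3
Reactants: 5 (2S,5R)-5-allyl-2-tert-butyl-5-methyl-1,3-dioxolan-4-one
Product: 6 (R)-2-hydroxy-N-methoxy-N,2-dimethylpent-4-enamide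
Conditions: MeNHOMe·HCl, i-PrMgCl, THF, −20 → 0 °C
Reagents that add atoms: N,O-dimethylhydroxylamine hydrochloride, CNOC.Cl
Why: Aminolysis of the acylal lactone by the magnesium amide opens the ring and the hemiacetal alkoxide expels pivalaldehyde, giving the Weinreb amide without touching the quaternary centre.

Step 4
Reactants: 7 tert-butyldimethyl(prop-2-yn-1-yloxy)silane; 8 acrolein
Product: 10 rac-6-[(tert-butyldimethylsilyl)oxy]hex-1-en-4-yn-3-ol, via lithium acetylide 9 (not isolated)
Conditions: n-BuLi, THF, −78 °C; then acrolein, −78 °C; H2O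
Reagents that add atoms: none
Why: 1,2-Addition of a hard lithium acetylide to the aldehyde carbon of an enal gives the vinyl alkynyl carbinol (C6 of the target) as the racemate.

Step 5
Reactants: 10 rac-6-[(tert-butyldimethylsilyl)oxy]hex-1-en-4-yn-3-ol
Product: 11 (S)-6-[(tert-butyldimethylsilyl)oxy]hex-1-en-4-yn-3-ol
Conditions: Ti(OiPr)4 (cat.), L-(+)-diisopropyl tartrate, t-BuOOH (0.6 equiv), 4 Å MS, CH2Cl2, −20 °C
Reagents that add atoms: none
Why: Sharpless kinetic resolution of a 1-alken-3-ol: by the empirical model for L-(+)-tartrate the vinyl group of the R enantiomer is epoxidised much faster, so stopping a little beyond half conversion should leave the S alcohol in high enantiomeric purity.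

Step 6
Reactants: 11 (S)-6-[(tert-butyldimethylsilyl)oxy]hex-1-en-4-yn-3-ol
Product: 13 (3S,4Z)-6-[(tert-butyldimethylsilyl)oxy]-5-iodohexa-1,4-dien-3-ol, via cyclic alkenylaluminate 12 (not isolated)
Conditions: NaAlH2(OCH2CH2OMe)2, THF, 0 °C; EtOAc; then I2, THF, −78 → 0 °C
Reagents that add atoms: iodine, II
Why: Alkoxide-directed trans-hydroalumination puts hydride on C5 and aluminium on C4 in a five-membered oxaaluminacycle, and iodinolysis with retention gives the iodoalkene with iodine cis to the carbinol carbon (the 4Z geometry of the target), the low temperature suppressing β-elimination of the silyloxy group.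

Step 7
Reactants: 13 (3S,4Z)-6-[(tert-butyldimethylsilyl)oxy]-5-iodohexa-1,4-dien-3-ol
Product: 14 (3S,4Z)-6-[(tert-butyldimethylsilyl)oxy]-5-iodo-3-[(triethylsilyl)oxy]hexa-1,4-diene
Conditions: Et3SiCl, imidazole, CH2Cl2, 0 °C
Reagents that add atoms: chlorotriethylsilane, CC[Si](Cl)(CC)CC
Why: Standard silylation caps the C6 oxygen so that it cannot add to the ynone later and can be freed selectively beside the primary TBS ether.

Step 8
Reactants: 14 (3S,4Z)-6-[(tert-butyldimethylsilyl)oxy]-5-iodo-3-[(triethylsilyl)oxy]hexa-1,4-diene; 15 ethynylmagnesium bromide (HC≡CMgBr)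
Product: 17 (3S,4E)-5-{[(tert-butyldimethylsilyl)oxy]methyl}-3-[(triethylsilyl)oxy]hepta-1,4-dien-6-yne (ethynyl cis to C3), via ethynylzinc bromide 16 (not isolated)
Conditions: HC≡CMgBr, ZnBr2, THF, 0 °C; then 14, Pd(PPh3)4 (5 mol%), THF, 23 °C
Reagents that add atoms: none
Why: Negishi coupling of the alkenyl iodide with ethynylzinc bromide proceeds with retention of alkene geometry and gives the terminal enyne directly.

Step 9
Reactants: 17 (3S,4E)-5-{[(tert-butyldimethylsilyl)oxy]methyl}-3-[(triethylsilyl)oxy]hepta-1,4-dien-6-yne; 6 (R)-2-hydroxy-N-methoxy-N,2-dimethylpent-4-enamide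
Product: 20 (4R,8E,10S)-8-{[(tert-butyldimethylsilyl)oxy]methyl}-4-hydroxy-4-methyl-10-[(triethylsilyl)oxy]dodeca-1,8,11-trien-6-yn-5-one, via lithium acetylide 18 (not isolated), via lithium alkoxide 19 (not isolated)
Conditions: 17, n-BuLi, THF, −78 °C; 6, LiN(SiMe3)2, THF, −78 °C; combine, −78 → 0 °C; H2O
Reagents that add atoms: none
Why: Acylation of the lithium acetylide by the Weinreb amide stops at the chelated tetrahedral intermediate and releases the ynone on work-up, prior deprotonation of the tertiary hydroxyl saving an equivalent of acetylide.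

Step 10
Reactants: 20 (4R,8E,10S)-8-{[(tert-butyldimethylsilyl)oxy]methyl}-4-hydroxy-4-methyl-10-[(triethylsilyl)oxy]dodeca-1,8,11-trien-6-yn-5-one
Product: 21 (R)-2-allyl-5-[(2Z,4S)-1-[(tert-butyldimethylsilyl)oxy]-4-[(triethylsilyl)oxy]hexa-2,5-dien-2-yl]-2-methylfuran-3(2H)-one
Conditions: (4-CF3C6H4)3PAuCl (5 mol%), AgOTf (5 mol%), toluene, 23 °C
Reagents that add atoms: none
Why: Cycloisomerisation of a γ-hydroxy alkynone by cationic monovalent gold: π-activation lets the tertiary hydroxyl add to C3 in a 5-endo-dig mode and protodeauration gives the 3(2H)-furanone, with C10 untouched and the silylated C6 oxygen unable to compete.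

Step 11
Reactants: 21 (R)-2-allyl-5-[(2Z,4S)-1-[(tert-butyldimethylsilyl)oxy]-4-[(triethylsilyl)oxy]hexa-2,5-dien-2-yl]-2-methylfuran-3(2H)-one
Product: 22 (4Z,6S,7Z,10R)-15-[(tert-butyldimethylsilyl)oxy]-6-[(triethylsilyl)oxy]-3,10-epoxy-11,12,13-trinorgermacra-2,4,7-trien-1-one (furanone-bridged ten-membered carbocycle)
Conditions: second-generation Grubbs catalyst (H2IMes)(PCy3)Cl2Ru=CHPh (10 mol%), CH2Cl2 (0.002 M), 40 °C
Reagents that add atoms: none
Why: Ring-closing metathesis joins the two monosubstituted alkenes, the trisubstituted electron-poor C4=C5 and C2=C3 alkenes are inert, and the nine-membered oxa-bridged ring can hold the new C7=C8 alkene only as Z.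

Step 12
Reactants: 22 (4Z,6S,7Z,10R)-15-[(tert-butyldimethylsilyl)oxy]-6-[(triethylsilyl)oxy]-3,10-epoxy-11,12,13-trinorgermacra-2,4,7-trien-1-one
Product: 23 (4Z,6S,7Z,10R)-15-[(tert-butyldimethylsilyl)oxy]-6-hydroxy-3,10-epoxy-11,12,13-trinorgermacra-2,4,7-trien-1-one
Conditions: PPTS (cat.), MeOH/CH2Cl2, 0 °C
Reagents that add atoms: none
Why: Acid-catalysed methanolysis cleaves the triethylsilyl ether far faster than the tert-butyldimethylsilyl ether, and weak acid at 0 °C should not ionise the doubly allylic alcohol.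

Step 13
Reactants: 23 (4Z,6S,7Z,10R)-15-[(tert-butyldimethylsilyl)oxy]-6-hydroxy-3,10-epoxy-11,12,13-trinorgermacra-2,4,7-trien-1-one; 24 propiolic acid
Product: 25 (4Z,6S,7Z,10R)-15-[(tert-butyldimethylsilyl)oxy]-1-oxo-3,10-epoxy-11,12,13-trinorgermacra-2,4,7-trien-6-yl propiolate
Conditions: DCC, DMAP (5 mol%), CH2Cl2, −20 → 0 °C
Reagents that add atoms: none
Why: Steglich esterification leaves the C6–O bond intact (retention), and low temperature with little DMAP limits amine-induced oligomerisation of the propiolate.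

Step 14
Reactants: 25 (4Z,6S,7Z,10R)-15-[(tert-butyldimethylsilyl)oxy]-1-oxo-3,10-epoxy-11,12,13-trinorgermacra-2,4,7-trien-6-yl propiolate
Product: 26 (4Z,6R,7S,8R,10R)-15-[(tert-butyldimethylsilyl)oxy]-1-oxo-8-(4,4,5,5-tetramethyl-1,3,2-dioxaborolan-2-yl)-3,10-epoxygermacra-2,4,11(13)-trien-12,6-olide
Conditions: Pd(OAc)2 (10 mol%), B2pin2 (1.3 equiv), MeOH (1.5 equiv), toluene, 50 °C
Reagents that add atoms: bis(pinacolato)diboron, CC1(C)OB(OC1(C)C)B1OC(C)(C)C(C)(C)O1
Why: Proposed new method: a palladium hydride formed from Pd(OAc)2, B2pin2 and MeOH should add across the propiolate with hydride to C13 and palladium to C11, the resulting α-palladated acrylate should insert the ring Z-C7=C8 alkene by 5-exo-trig syn-carbopalladation (C11–C7, Pd–C8) and so close the γ-lactone, and transmetallation with B2pin2 followed by stereoretentive C–B reductive elimination should give the C8 boronate. The closest known reactions are the palladium-catalysed borylative cyclisation of carbon-, nitrogen- and ether-tethered 1,6-enynes with B2pin2 and the cyclisation of allylic alkynoates to α-alkylidene-γ-butyrolactones under divalent palladium; a propiolate ester adding to an endocyclic alkene has not been shown in the borylative manifold. C7 is set by the C6 stereocentre: allylic strain keeps H6 eclipsed with the Z-alkene, the ring bond C6–C5 covers one π-face and the ester oxygen sits on the other, so the tether delivers C11 to the peripheral face and H6 and H7 end up trans. C8 follows from the syn insertion and from retention in the C–B bond formation, which together give the C11/C8-heteroatom syn relationship of the target. The step needs C7=C8 to react in preference to the trisubstituted, cross-conjugated C4=C5 alkene (closure there would place palladium on a tertiary carbon), borylation to outrun β-hydride loss toward C9 (H7 is anti to palladium), and the doubly allylic ester not to ionise on zerovalent palladium, for which phosphine-free conditions in toluene are chosen. The ester must react through its minor s-cis rotamer, which 50 °C should allow.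

Step 15
Reactants: 26 (4Z,6R,7S,8R,10R)-15-[(tert-butyldimethylsilyl)oxy]-1-oxo-8-(4,4,5,5-tetramethyl-1,3,2-dioxaborolan-2-yl)-3,10-epoxygermacra-2,4,11(13)-trien-12,6-olide
Product: 27 (4Z,6R,7R,8R,10R)-15-[(tert-butyldimethylsilyl)oxy]-8-hydroxy-1-oxo-3,10-epoxygermacra-2,4,11(13)-trien-12,6-olide
Conditions: NaBO3·4H2O, THF/H2O (1:1), 0 → 23 °C
Reagents that add atoms: sodium perborate tetrahydrate (NaBO3·4H2O), [Na+].[Na+].O[B-]1(O)OO[B-](O)(O)OO1
Why: Boronate oxidation by 1,2-migration of C8 from boron to oxygen proceeds with retention, and the weakly basic perborate is chosen to spare the α-methylene lactone.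

Step 16
Reactants: 27 (4Z,6R,7R,8R,10R)-15-[(tert-butyldimethylsilyl)oxy]-8-hydroxy-1-oxo-3,10-epoxygermacra-2,4,11(13)-trien-12,6-olide; 28 isobutyryl chloride
Product: 29 (4Z,6R,7R,8R,10R)-15-[(tert-butyldimethylsilyl)oxy]-8-(isobutyryloxy)-1-oxo-3,10-epoxygermacra-2,4,11(13)-trien-12,6-olide
Conditions: pyridine, DMAP (cat.), CH2Cl2, 0 → 23 °C
Reagents that add atoms: none
Why: Acylation of the secondary alcohol by the acid chloride under nucleophilic catalysis touches no stereocentre.

Step 17
Reactants: 29 (4Z,6R,7R,8R,10R)-15-[(tert-butyldimethylsilyl)oxy]-8-(isobutyryloxy)-1-oxo-3,10-epoxygermacra-2,4,11(13)-trien-12,6-olide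
Product: 30 (4Z,6R,7R,8R,10R)-15-hydroxy-8-(isobutyryloxy)-1-oxo-3,10-epoxygermacra-2,4,11(13)-trien-12,6-olide (CNP0176924.3)
Conditions: HF·pyridine, pyridine, THF, 0 → 23 °C
Reagents that add atoms: none
Why: Fluoride-mediated cleavage of the primary silyl ether under buffered acidic conditions should leave both esters, the furanone and the exocyclic enoate intact.

**Compound list**
1 | (S)-lactic acid | C[C@H](O)C(=O)O | starting material
2 | (2S,5S)-2-tert-butyl-5-methyl-1,3-dioxolan-4-one | C[C@@H]1O[C@H](C(C)(C)C)OC1=O | intermediate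
3 | allyl bromide | C=CCBr | starting material
4 | lithium enolate of 2 | CC1=C(O[Li])O[C@@H](C(C)(C)C)O1 | intermediate (not isolated)
5 | (2S,5R)-5-allyl-2-tert-butyl-5-methyl-1,3-dioxolan-4-one | C[C@]1(CC=C)O[C@H](C(C)(C)C)OC1=O | intermediate
6 | (R)-2-hydroxy-N-methoxy-N,2-dimethylpent-4-enamide | C=CC[C@@](C)(O)C(=O)N(C)OC | intermediate
7 | tert-butyldimethyl(prop-2-yn-1-yloxy)silane | C#CCO[Si](C)(C)C(C)(C)C | starting material
8 | acrolein | C=CC=O | starting material
9 | lithium acetylide of 7 | [Li]C#CCO[Si](C)(C)C(C)(C)C | intermediate (not isolated)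
10 | rac-6-[(tert-butyldimethylsilyl)oxy]hex-1-en-4-yn-3-ol | C=CC(O)C#CCO[Si](C)(C)C(C)(C)C | intermediate
11 | (S)-6-[(tert-butyldimethylsilyl)oxy]hex-1-en-4-yn-3-ol | C=C[C@H](O)C#CCO[Si](C)(C)C(C)(C)C | intermediate
12 | sodium cyclic alkenylaluminate (five-membered oxaaluminacycle, Al on C4) | C=C[C@@H]1O[Al-](OCCOC)(OCCOC)C(CO[Si](C)(C)C(C)(C)C)=C1.[Na+] | intermediate (not isolated)
13 | (3S,4Z)-6-[(tert-butyldimethylsilyl)oxy]-5-iodohexa-1,4-dien-3-ol | C=C[C@H](O)/C=C(\I)CO[Si](C)(C)C(C)(C)C | intermediate
14 | (3S,4Z)-6-[(tert-butyldimethylsilyl)oxy]-5-iodo-3-[(triethylsilyl)oxy]hexa-1,4-diene | C=C[C@H](O[Si](CC)(CC)CC)/C=C(\I)CO[Si](C)(C)C(C)(C)C | intermediate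
15 | ethynylmagnesium bromide | C#C[Mg]Br | starting material
16 | ethynylzinc bromide | C#C[Zn]Br | intermediate (not isolated)
17 | (3S,4E)-5-{[(tert-butyldimethylsilyl)oxy]methyl}-3-[(triethylsilyl)oxy]hepta-1,4-dien-6-yne | C=C[C@H](O[Si](CC)(CC)CC)/C=C(\C#C)CO[Si](C)(C)C(C)(C)C | intermediate
18 | lithium acetylide of 17 | C=C[C@H](O[Si](CC)(CC)CC)/C=C(\C#C[Li])CO[Si](C)(C)C(C)(C)C | intermediate (not isolated)
19 | lithium alkoxide of 6 | C=CC[C@@](C)(O[Li])C(=O)N(C)OC | intermediate (not isolated)
20 | (4R,8E,10S)-8-{[(tert-butyldimethylsilyl)oxy]methyl}-4-hydroxy-4-methyl-10-[(triethylsilyl)oxy]dodeca-1,8,11-trien-6-yn-5-one | C=CC[C@@](C)(O)C(=O)C#C/C(CO[Si](C)(C)C(C)(C)C)=C\[C@@H](O[Si](CC)(CC)CC)C=C | intermediate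
21 | (R)-2-allyl-5-[(2Z,4S)-1-[(tert-butyldimethylsilyl)oxy]-4-[(triethylsilyl)oxy]hexa-2,5-dien-2-yl]-2-methylfuran-3(2H)-one | C=CC[C@@]1(C)OC(=CC1=O)/C(CO[Si](C)(C)C(C)(C)C)=C\[C@@H](O[Si](CC)(CC)CC)C=C | intermediate
22 | (4Z,6S,7Z,10R)-15-[(tert-butyldimethylsilyl)oxy]-6-[(triethylsilyl)oxy]-3,10-epoxy-11,12,13-trinorgermacra-2,4,7-trien-1-one | CC[Si](CC)(CC)O[C@@H]1/C=C(/CO[Si](C)(C)C(C)(C)C)C2=CC(=O)[C@@](C)(C/C=C\1)O2 | intermediate
23 | (4Z,6S,7Z,10R)-15-[(tert-butyldimethylsilyl)oxy]-6-hydroxy-3,10-epoxy-11,12,13-trinorgermacra-2,4,7-trien-1-one | O[C@@H]1/C=C(/CO[Si](C)(C)C(C)(C)C)C2=CC(=O)[C@@](C)(C/C=C\1)O2 | intermediate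
24 | propiolic acid | C#CC(=O)O | starting material
25 | C6 propiolate of 23 (key-step precursor) | C#CC(=O)O[C@@H]1/C=C(/CO[Si](C)(C)C(C)(C)C)C2=CC(=O)[C@@](C)(C/C=C\1)O2 | intermediate
26 | C8 pinacol boronate of the lactone-fused macrocycle (6R,7S,8R,10R) | C=C1C(=O)O[C@@H]2/C=C(/CO[Si](C)(C)C(C)(C)C)C3=CC(=O)[C@@](C)(C[C@@H](B4OC(C)(C)C(C)(C)O4)[C@@H]12)O3 | intermediate
27 | C8 alcohol (6R,7R,8R,10R), 15-O-TBS | C=C1C(=O)O[C@@H]2/C=C(/CO[Si](C)(C)C(C)(C)C)C3=CC(=O)[C@@](C)(C[C@@H](O)[C@@H]12)O3 | intermediate
28 | isobutyryl chloride | CC(C)C(Cl)=O | starting material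
29 | C8 isobutyrate, 15-O-TBS | C=C1C(=O)O[C@@H]2/C=C(/CO[Si](C)(C)C(C)(C)C)C3=CC(=O)[C@@](C)(C[C@@H](OC(=O)C(C)C)[C@@H]12)O3 | intermediate
30 | CNP0176924.3 | C=C1C(=O)O[C@@H]2/C=C(/CO)C3=CC(=O)[C@@](C)(C[C@@H](OC(=O)C(C)C)[C@@H]12)O3 | target

**Step count**
Total: 17 steps. Longest linear sequence: 14 steps (7 → 30, steps 4–17); the amide arm (1 → 6) is three steps and joins at step 9.

**Steps most likely to fail**

Step 14 (labelled step). The C8 alkylpalladium may lose a β-hydride toward C9 before it is borylated, zerovalent palladium may ionise the doubly allylic ester, or closure may be too slow because the ester rests in its s-trans rotamer. The fallback uses an ether tether, the tether class on which this borylative cyclisation is established, and sets out from alcohol 23. Williamson propargylation (NaH, propargyl bromide, THF, 0 °C) would give the C6 propargyl ether F1. Pd(OAc)2, B2pin2 and MeOH in toluene should then give the 3-methylenetetrahydrofuran C8 boronate F2 by the same syn course and facial control. Perborate oxidation would give the C8 alcohol F3, which has no Michael acceptor to protect, and isobutyryl chloride 28 with pyridine would give the C8 isobutyrate F4. Allylic oxidation of the ring O–CH2 group next to the exocyclic alkene (CrO3, 3,5-dimethylpyrazole, CH2Cl2, −20 °C) would then install the lactone carbonyl, and the sequence comes back to the route at 29.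

Step 11. Cross-metathesis oligomerisation may outrun closure of the strained, furanone-bridged nine-membered ring, and the hindered allylic silyl ether may initiate slowly. The fallback reverses the order of ring formation and sets out from hydroxy ynone 20. Metathesis on this open chain, with no furanone yet to constrain it, would close the ten-membered carbocycle to the (4E,6S,7Z,10R)-10-hydroxy-10-methyl-4-{[(tert-butyldimethylsilyl)oxy]methyl}-6-[(triethylsilyl)oxy]cyclodeca-4,7-dien-2-yn-1-one F5; its internal, electron-poor alkyne should be a poor partner for enyne metathesis. Transannular 5-endo-dig addition of the C10 hydroxyl to C3 under the gold conditions of step 10 would then build the furanone bridge, and the sequence comes back to the route at 22.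

Step 15. Hydroperoxide may attack the exocyclic enoate as a nucleophile (epoxidation or conjugate addition), or the basic medium may open the lactone and let it reclose onto the new C8 hydroxyl. The fallback masks the enoate and sets out from boronate 26. Conjugate addition of Me2NH (THF, 23 °C) would give the 13-(dimethylamino)-11,13-dihydro boronate F6, expected mainly with the aminomethyl group cis to H7; the C11 configuration is erased later. Perborate oxidation would give the amino alcohol F7; any N-oxide formed would undergo Cope elimination to 27 and do no harm. Acylation with 28 would give the amino isobutyrate F8, and N-methylation (MeI) followed by elimination (NaHCO3) would restore the methylene group. The sequence comes back to the route at 29.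

**Further compounds**
F1 | step 14 | C6 propargyl ether of 23 | C#CCO[C@@H]1/C=C(/CO[Si](C)(C)C(C)(C)C)C2=CC(=O)[C@@](C)(C/C=C\1)O2
F2 | step 14 | 12-deoxo (3-methylenetetrahydrofuran) C8 pinacol boronate | C=C1CO[C@@H]2/C=C(/CO[Si](C)(C)C(C)(C)C)C3=CC(=O)[C@@](C)(C[C@@H](B4OC(C)(C)C(C)(C)O4)[C@@H]12)O3
F3 | step 14 | 12-deoxo C8 alcohol | C=C1CO[C@@H]2/C=C(/CO[Si](C)(C)C(C)(C)C)C3=CC(=O)[C@@](C)(C[C@@H](O)[C@@H]12)O3
F4 | step 14 | 12-deoxo C8 isobutyrate | C=C1CO[C@@H]2/C=C(/CO[Si](C)(C)C(C)(C)C)C3=CC(=O)[C@@](C)(C[C@@H](OC(=O)C(C)C)[C@@H]12)O3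
F5 | step 11 | (4E,6S,7Z,10R)-10-hydroxy-10-methyl-4-{[(tert-butyldimethylsilyl)oxy]methyl}-6-[(triethylsilyl)oxy]cyclodeca-4,7-dien-2-yn-1-one | C[C@@]1(O)C/C=C\[C@H](O[Si](CC)(CC)CC)/C=C(/CO[Si](C)(C)C(C)(C)C)C#CC1=O
F6 | step 15 | 13-(dimethylamino)-11,13-dihydro C8 boronate | CN(C)C[C@@H]1C(=O)O[C@@H]2/C=C(/CO[Si](C)(C)C(C)(C)C)C3=CC(=O)[C@@](C)(C[C@@H](B4OC(C)(C)C(C)(C)O4)[C@@H]12)O3
F7 | step 15 | 13-(dimethylamino)-11,13-dihydro C8 alcohol | CN(C)C[C@@H]1C(=O)O[C@@H]2/C=C(/CO[Si](C)(C)C(C)(C)C)C3=CC(=O)[C@@](C)(C[C@@H](O)[C@@H]12)O3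
F8 | step 15 | 13-(dimethylamino)-11,13-dihydro C8 isobutyrate | CN(C)C[C@@H]1C(=O)O[C@@H]2/C=C(/CO[Si](C)(C)C(C)(C)C)C3=CC(=O)[C@@](C)(C[C@@H](OC(=O)C(C)C)[C@@H]12)O3
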